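The constants of this flask are shared: one temperature throughout, and free catalyst at 6.00 mM in the spring, autumn, summer and winter runs.

| setting | spring | autumn | summer | noon | winter |
|---|---|---|---|---|---|
| starting material | 120 mM | 48.0 mM | 240 mM | 120 mM | 780 mM |
| free catalyst | 6.00 mM | 6.00 mM | 6.00 mM | 12.0 mM | 6.00 mM |
| time |  |  |  |  | 19 h |

- spring run (time / h: [product] / mM): 0.68: 0.4; 2.1: 7.1; 4.0: 16.2; 6.3: 26.1; 9.0: 36.5; 12: 46.0; 15: 52.7; 19: 57.9
- autumn run (time / h: [product] / mM): 0.68: 1.8; 2.1: 3.6; 4.0: 7.2; 6.3: 10.6; 9.0: 15.1; 12: 18.1; 15: 20.1; 19: 23.0
- summer run (time / h: [product] / mM): 0.68: 2.5; 2.1: 13.9; 4.0: 32.4; 6.3: 51.3; 9.0: 71.9; 12: 89.2; 15: 103.3; 19: 115.0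
- noon run (time / h: [product] / mM): 0.68: 3.1; 2.1: 11.0; 4.0: 22.9; 6.3: 39.5; 9.0: 51.3; 12: 62.9; 15: 73.4; 19: 80.8

(standard deviation of a reading: 1 mM)

- Overall: starting material -> product, with free catalyst as catalyst.
- Constant volume, constant temperature.
- An order is taken over about fifteen percent of the charge, up and down.

- order of the initial rate in [free catalyst], near the charge of the spring run, the rate being that where two percent of its starting material are product
- order of the initial rate in [starting material], near the charge of the spring run, the rate being that where two percent of its starting material are product (one fixed amount of product, the same in the runs compared)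
- product in the winter run at 19 h, as a share of the starting material charged

The spring run holds an apparent contradiction. Between 6.3 h and 9.0 h it makes 3.85 mM h⁻¹, and between 15 h and 19 h it makes 1.30 mM h⁻¹, a third of that. Yet the starting material left goes from 83.5 mM at 9.0 h to 62.1 mM at 19 h.

So in the spring run the rate falls faster than the starting material. The pseudo-first-order coefficient, the rate per mM of starting material, must therefore drop between those two stretches of the spring run. The readings at 19 h show no trend with the charge: the autumn run has turned 47.9%, the spring run 48.2% and the summer run 47.9%.

The useful quantity is the share of the charge turned into product at 19 h with 6.00 mM of free catalyst, pooled over the autumn, spring and summer runs: 48.0%. Carried to the winter charge, it gives 375 mM of product.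

The forecast gives 0.48 for the order in free catalyst and 0.8 for the order in starting material. It gives 46% for the winter share, starting from the ground that “The fraction converted at a given time doesn't depend on the charge”. Its share stands lower than the pooled one.

The winter run gives 48.0%, which is 375 mM of product against the 375 mM reckoned. The orders are 0.43 in free catalyst and 0.72 in starting material. The noon run has the charge of starting material of the spring run with twice the free catalyst, and there the pooled share gives 57.6 mM at 19 h, but the reading is 80.8 mM.

    2 active catalyst ⇌ catalyst dimer, settled at all times (1310 M⁻¹)
    active catalyst + starting material → product + active catalyst (44.64 M⁻¹ h⁻¹)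
    active catalyst → spent catalyst (0.3488 h⁻¹)
    free catalyst → active catalyst (0.3996 h⁻¹)

At 19 h the winter run still holds 405 mM of starting material. The conversion of active catalyst into spent catalyst holds the share of the winter run down. The winter run as it stands reaches 48.0%, and the same run with that step taken away reaches 64.3%.

(The earlier runs and the new flask come from a simulation from invented constants, noise included.)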